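**Retrosynthetic overview**
1. Target 9 is the 25-membered ring oxacyclopentacosan-2-one (24 C and 1 O; C1 = carbonyl carbon, C24 = O-bound CH2). It is opened at the C5–C6 bond, through the ring olefins 7 and 8 (C5=C6), to the open-chain diene ester 6: ring-closing olefin metathesis with hydrogenation in the same flask.
2. Enabling feature: C5–C6 lies in the unbranched all-CH2 arc of the ring, three CH2 groups (C2–C4) from the lactone carbonyl C1 and eighteen (C7–C24) from the ring oxygen. Both ends are therefore unhindered terminal vinyl groups, a C5 alkylidene can reach the ester carbonyl only through a seven-membered chelate, and neither a stereocentre nor an olefin geometry has to be controlled.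
3. 6 is cut at the sp3–sp3 bond C15–C16 (copper-catalysed Grignard/alkyl bromide coupling that tolerates the ester) into bromo ester 3 and 11-bromoundec-1-ene 4; 3 comes from 9-bromononan-1-ol 1 and hex-5-enoic acid 2 by esterification.
4. Ring order: a single ring, the 25-membered lactone, closed in the last step; no protecting groups.

Key step: step 3

Remark: 1, 2 and 4 are taken as commercial; 7 and 8 are the two geometric isomers expected side by side from the ring closure (not one from the other), and both are reduced to 9, so the olefin geometry is of no consequence.

**Route**

Step 1
Reactants: 1 9-bromononan-1-ol; 2 hex-5-enoic acid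
Product: 3 9-bromononyl hex-5-enoate
Conditions: DCC (1.1 equiv), DMAP (10 mol%), CH2Cl2, 0 °C to rt
Reagents that add atoms: none
Why: Steglich esterification, in which DMAP relays the acyl group from the O-acylisourea of 2 to the primary alcohol of 1 faster than the O-to-N acyl shift, while the primary bromide and the terminal alkene are inert under these neutral conditions; no stereocentre is formed.

Step 2
Reactants: 3 9-bromononyl hex-5-enoate; 4 11-bromoundec-1-ene
Product: 6 icos-19-enyl hex-5-enoate, via undec-10-enylmagnesium bromide 5 (not isolated)
Conditions: 4 (1.3 equiv), Mg, THF, 40 °C; then added over 2 h to 3, Li2CuCl4 (3 mol%), NMP (4 equiv), THF, 0 °C to rt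
Reagents that add atoms: none
Why: Copper-catalysed sp3–sp3 cross-coupling of a primary alkyl Grignard reagent with a primary alkyl bromide (Li2CuCl4 with NMP as cosolvent), in which substitution at the C–Br carbon by the transient alkylcopper species should be much faster than addition of the slowly added Grignard reagent to the ester carbonyl, so the hex-5-enoate and both terminal alkenes should survive; no stereocentre is formed.

Step 3
Reactants: 6 icos-19-enyl hex-5-enoate
Product: 9 24-tetracosanolide (oxacyclopentacosan-2-one), via (E)-oxacyclopentacos-6-en-2-one 7 (not isolated), via (Z)-oxacyclopentacos-6-en-2-one 8 (not isolated)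
Conditions: second-generation Grubbs catalyst RuCl2(=CHPh)(H2IMes)(PCy3) (5 mol%), CH2Cl2 (slow addition of 6, 2 mM final), 40 °C, Ar sweep; then H2 purge, 10% Pd/C, H2 (1 atm), rt, same flask
Reagents that add atoms: none
Why: Ring-closing olefin metathesis followed by hydrogenation in the same flask: the ruthenium alkylidene formed at one terminal vinyl group of 6 adds to the other in a [2+2] cycloaddition, cycloreversion of the ruthenacyclobutane expels ethylene and forms the C5=C6 double bond of 7 and 8, and H2 on Pd/C then saturates it to the C5–C6 single bond of 9. The closest known reaction type is the ring-closing metathesis of open-chain alkenyl alkenoates to 14- to 21-membered musk lactones followed by hydrogenation of the E/Z mixture. The 25-membered ring is closed by end-to-end macrocyclisation of a conformationally unbiased chain under ring-chain equilibrium, strain-free and driven by loss of volatile ethylene. No stereocentre is created, and the geometry of the new olefin needs no control because both isomers give the same saturated lactone. The selectivity that is needed is ring closure over intermolecular acyclic diene metathesis; it is secured by slow addition at high dilution and by the reversibility of metathesis at the unhindered 1,2-disubstituted olefins (oligomers should back-bite to the monomeric ring), while the ester carbonyl, three CH2 groups away from C5, can form only a weak seven-membered chelate and should not sequester the catalyst. In the second stage H2 first destroys the remaining alkylidene, and Pd/C at 1 atm should reduce only the ring olefin and leave the lactone untouched.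

**Compound list**
1 | 9-bromononan-1-ol | OCCCCCCCCCBr | starting material
2 | hex-5-enoic acid | OC(=O)CCCC=C | starting material
3 | 9-bromononyl hex-5-enoate | C=CCCCC(=O)OCCCCCCCCCBr | intermediate
4 | 11-bromoundec-1-ene | C=CCCCCCCCCCBr | starting material
5 | undec-10-enylmagnesium bromide (not isolated) | C=CCCCCCCCCC[Mg]Br | intermediate
6 | icos-19-enyl hex-5-enoate | C=CCCCC(=O)OCCCCCCCCCCCCCCCCCCC=C | intermediate
7 | (E)-oxacyclopentacos-6-en-2-one, (E)-tetracos-5-en-24-olide (not isolated) | O=C1CCC/C=C/CCCCCCCCCCCCCCCCCCO1 | intermediate
8 | (Z)-oxacyclopentacos-6-en-2-one, (Z)-tetracos-5-en-24-olide (not isolated) | O=C1CCC/C=C\CCCCCCCCCCCCCCCCCCO1 | intermediate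
9 | 24-tetracosanolide (oxacyclopentacosan-2-one) | O=C1CCCCCCCCCCCCCCCCCCCCCCCO1 | target

**Totals**
Total step count: 3. Longest linear sequence: 3 steps (1 and 2 to 3, then 6, then 9).

**Steps most likely to fail**

Step 3. The risks are ring closure losing to intermolecular metathesis (chain growth to oligomers) at practical concentrations, olefin migration before ring closure leading to ring contraction, and sluggish hydrogenation in the dilute solution. Fallback (sets out from 2 and 5, comes back at 9): the C5–C6 bond is made intermolecularly and the ring is closed at the O–C24 bond instead.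
- Grignard reagent 5 is coupled with a threefold excess of commercial 1,9-dibromononane (BrCCCCCCCCCBr; Li2CuCl4 cat., THF, 0 °C) to give 20-bromoicos-1-ene F1.
- Cross-metathesis of F1 with an excess of 2 (RuCl2(=CHPh)(H2IMes)(PCy3), CH2Cl2, 40 °C, 0.2 M) should give (E)-24-bromotetracos-5-enoic acid F2 together with (Z)-24-bromotetracos-5-enoic acid F3.
- Hydrogenation of the mixture (H2, PtO2, EtOAc, rt), which should spare the primary bromide, gives 24-bromotetracosanoic acid F4.
- Slow addition of F4 to Cs2CO3 in DMF at 80 °C forms caesium 24-bromotetracosanoate F5 in the flask, which should close the 25-membered ring by intramolecular SN2 O-alkylation (caesium-carboxylate macrolactonisation) to give 9.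

Step 2. The risks are 1,2-addition of the Grignard reagent to the ester carbonyl or enolisation of the ester in competition with the copper-catalysed substitution, and Wurtz-type homocoupling during Grignard formation. Fallback (sets out from 1, uses 5 and 2, comes back at 6): the C15–C16 coupling is moved in front of the esterification so that no ester meets the Grignard reagent.
- 1 is silylated (TBSCl, imidazole, DMF, rt) to (9-bromononyloxy)(tert-butyl)dimethylsilane F6.
- F6 is coupled with 5 (Li2CuCl4 cat., THF, 0 °C) to tert-butyl(icos-19-enyloxy)dimethylsilane F7.
- Acid methanolysis (HCl cat., MeOH, rt) releases icos-19-en-1-ol F8.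
- F8 is esterified with 2 (DCC, DMAP, CH2Cl2) to 6.

Step 1. The risks are O-to-N acyl migration of the activated acid to an unreactive N-acylurea and slow alkylation of DMAP or of the carboxylate by the primary bromide. Fallback (sets out from 2, comes back at 3): the ester is made at its O–alkyl bond instead of its acyl–O bond. 2 is converted with Cs2CO3 in DMF into caesium hex-5-enoate F9, which is alkylated at rt with a fourfold excess of commercial 1,9-dibromononane (BrCCCCCCCCCBr) to give 3 directly; the excess dibromide should suppress double alkylation and is recovered.

**Further compounds**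
F1 | step 3 | 20-bromoicos-1-ene | C=CCCCCCCCCCCCCCCCCCCBr
F2 | step 3 | (E)-24-bromotetracos-5-enoic acid | OC(=O)CCC/C=C/CCCCCCCCCCCCCCCCCCBr
F3 | step 3 | (Z)-24-bromotetracos-5-enoic acid | OC(=O)CCC/C=C\CCCCCCCCCCCCCCCCCCBr
F4 | step 3 | 24-bromotetracosanoic acid | OC(=O)CCCCCCCCCCCCCCCCCCCCCCCBr
F5 | step 3 | caesium 24-bromotetracosanoate | [Cs+].[O-]C(=O)CCCCCCCCCCCCCCCCCCCCCCCBr
F6 | step 2 | (9-bromononyloxy)(tert-butyl)dimethylsilane | CC(C)(C)[Si](C)(C)OCCCCCCCCCBr
F7 | step 2 | tert-butyl(icos-19-enyloxy)dimethylsilane | CC(C)(C)[Si](C)(C)OCCCCCCCCCCCCCCCCCCC=C
F8 | step 2 | icos-19-en-1-ol | OCCCCCCCCCCCCCCCCCCC=C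
F9 | step 1 | caesium hex-5-enoate | [Cs+].[O-]C(=O)CCCC=C
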